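**Retrosynthetic overview**

1. The target is traced back to its 6'-O-benzyl ether 17; the benzyl group is removed last by hydrogenolysis.
2. The plan rests on ring A: C5 (OH), C6 (OMe), C7 (OMe) and C8 (H) are exactly the four carbons of a 2,3-dimethoxycyclobutenone made from dimethyl squarate. Ring A is cut at C4a–C5, giving 14, in which that cyclobutenone hangs on C6 of a finished 2-aryl-4-pyranone.
3. The bond between the cyclobutenone and the pyranone (later C8–C8a) is cut by a Stille coupling into 6-stannylpyranone 10 and 4-chloro-2,3-dimethoxycyclobutenone 13.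
4. The pyranone (later ring C) is built from aryl methyl ketone 4 and 3-ethoxyacryloyl chloride; ring B comes intact from 3,4,5-trimethoxyphenol.
5. Order of rings: ring B (purchased), then ring C (pyranone), then the four-membered ring is attached, and ring A is closed last.

Key step: step 10

Remark: compounds 12, 13, 14 and 16 each carry one stereocenter and are used or formed as racemates; that carbon ends as an sp2 carbon of the achiral target.

**Step 1**
Reactants: 1 3,4,5-trimethoxyphenol
Product: 2 1-(2-hydroxy-4,5,6-trimethoxyphenyl)ethan-1-one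
Conditions: AcOH, BF3·OEt2, 90 °C; then H2O
Reagents that add atoms: acetic acid, CC(=O)O
Why: Friedel–Crafts (Fries-type) C-acetylation at one of the two equivalent free positions ortho to the phenol, which is activated by four oxygen substituents, with BF3 chelation of the ortho-hydroxy ketone preventing a second acylation.

**Step 2**
Reactants: 2 1-(2-hydroxy-4,5,6-trimethoxyphenyl)ethan-1-one; 3 benzyl bromide
Product: 4 1-[2-(benzyloxy)-4,5,6-trimethoxyphenyl]ethan-1-one
Conditions: K2CO3, DMF, 60 °C
Reagents that add atoms: none
Why: Williamson O-benzylation of the only acidic OH; warming in DMF overcomes the hydrogen bond to the ketone.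

**Step 3**
Reactants: 4 1-[2-(benzyloxy)-4,5,6-trimethoxyphenyl]ethan-1-one; 5 (E)-3-ethoxyacryloyl chloride
Product: 6 (E)-1-[2-(benzyloxy)-4,5,6-trimethoxyphenyl]-5-ethoxypent-4-ene-1,3-dione
Conditions: LiN(SiMe3)2 (2.2 equiv), THF, −78 °C; then 5, −78 → 0 °C; aq. NH4Cl
Reagents that add atoms: none
Why: Claisen-type C-acylation of the lithium enolate of the methyl ketone at the acyl chloride carbon, the second equivalent of base holding the product as its diketonate so that it is not acylated again.

**Step 4**
Reactants: 6 (E)-1-[2-(benzyloxy)-4,5,6-trimethoxyphenyl]-5-ethoxypent-4-ene-1,3-dione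
Product: 7 2-[2-(benzyloxy)-4,5,6-trimethoxyphenyl]-4H-pyran-4-one
Conditions: CF3CO2H, CH2Cl2, rt
Reagents that add atoms: none
Why: Acid-catalysed cyclocondensation in which the enol oxygen of the aryl ketone adds to the β-ethoxy enone carbon and ethanol is lost (addition–elimination), giving the γ-pyranone; an aryl benzyl ether should tolerate short exposure to CF3CO2H at room temperature.

**Step 5**
Reactants: 7 2-[2-(benzyloxy)-4,5,6-trimethoxyphenyl]-4H-pyran-4-one
Product: 9 2-[2-(benzyloxy)-4,5,6-trimethoxyphenyl]-6-iodo-4H-pyran-4-one, via pyranon-6-ylzinc chloride 8 (not isolated)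
Conditions: TMPZnCl·LiCl (TMP = 2,2,6,6-tetramethylpiperidide), THF, 25 °C; then I2, 0 °C
Reagents that add atoms: iodine, II
Why: Deprotonative zincation without added Lewis acid removes the most acidic ring hydrogen, the one on C6 next to the ring oxygen (the position corresponding to C2 of a chromone), and iodinolysis of the C–Zn bond fixes that position; the mild zinc amide should leave the benzylic CH2 and the arene C–H alone.

**Step 6**
Reactants: 9 2-[2-(benzyloxy)-4,5,6-trimethoxyphenyl]-6-iodo-4H-pyran-4-one
Product: 10 2-[2-(benzyloxy)-4,5,6-trimethoxyphenyl]-6-(tributylstannyl)-4H-pyran-4-one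
Conditions: (Bu3Sn)2 (2 equiv), Pd(PPh3)4 (5 mol %), toluene, 100 °C
Reagents that add atoms: hexabutylditin, CCCC[Sn](CCCC)(CCCC)[Sn](CCCC)(CCCC)CCCC
Why: Palladium-catalysed stannylation of a vinylogous acyl iodide (oxidative addition, Sn–Sn transmetalation, reductive elimination); the excess of distannane holds back homocoupling of product with unreacted iodide.

**Step 7**
Reactants: 11 dimethyl squarate
Product: 12 4-hydroxy-2,3-dimethoxycyclobut-2-en-1-one (racemic)
Conditions: LiAlH(O-t-Bu)3, THF, −78 → −20 °C; aq. potassium sodium tartrate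
Reagents that add atoms: none
Why: 1,2-Reduction of one of the two equivalent carbonyls by a bulky, mild hydride; the remaining carbonyl is then a vinylogous ester and resists further reduction, and the new stereocenter is formed without control as a racemate.

**Step 8**
Reactants: 12 4-hydroxy-2,3-dimethoxycyclobut-2-en-1-one (racemic)
Product: 13 4-chloro-2,3-dimethoxycyclobut-2-en-1-one (racemic)
Conditions: PPh3, N-chlorosuccinimide, CH2Cl2, −20 → 0 °C; used at once
Reagents that add atoms: N-chlorosuccinimide, O=C1CCC(=O)N1Cl
Why: Appel-type chlorination in which chloride displaces the alkoxyphosphonium group under neutral conditions, avoiding the acid-triggered loss of methanol that would lead to the methoxycyclobutenedione.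

**Step 9**
Reactants: 10 2-[2-(benzyloxy)-4,5,6-trimethoxyphenyl]-6-(tributylstannyl)-4H-pyran-4-one; 13 4-chloro-2,3-dimethoxycyclobut-2-en-1-one (racemic)
Product: 14 2-[2-(benzyloxy)-4,5,6-trimethoxyphenyl]-6-(2,3-dimethoxy-4-oxocyclobut-2-en-1-yl)-4H-pyran-4-one (racemic)
Conditions: PdCl2(PhCN)2 (5 mol %), tri(2-furyl)phosphine (10 mol %), dioxane, 45 °C
Reagents that add atoms: none
Why: Stille cross-coupling in which the allylic C4–Cl bond adds oxidatively to zerovalent palladium to give an η3-oxocyclobutenyl complex, the pyranonyl group moves from tin to palladium (helped by the weakly donating furylphosphine), and reductive elimination at the hydrogen-bearing terminus gives the conjugated 4-substituted cyclobutenone; the temperature is kept low so that ring expansion is left to step 10, and any material that has already rearranged is compound 17 and is carried along.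

**Step 10**
Reactants: 14 2-[2-(benzyloxy)-4,5,6-trimethoxyphenyl]-6-(2,3-dimethoxy-4-oxocyclobut-2-en-1-yl)-4H-pyran-4-one (racemic)
Product: 17 2-[2-(benzyloxy)-4,5,6-trimethoxyphenyl]-5-hydroxy-6,7-dimethoxy-4H-chromen-4-one, via vinylketene 15 (not isolated), via cyclohexadienone 16 (not isolated)
Conditions: toluene (0.02 M, dry, degassed), 110 °C, Ar
Reagents that add atoms: none
Why: Heating should open the cyclobutenone by conrotatory 4π electrocyclic cleavage of its C1–C4 bond to dimethoxy vinylketene 15, whose ketene carbon then bonds to pyranone C5 in a thermal 6π electrocyclization that forms the C4a–C5 bond and closes ring A as cyclohexadienone 16; enolization of the doubly activated C4a–H of 16 then gives the 5-phenol, hydrogen-bonded to the C4 carbonyl. The closest known reaction type is the thermal ring expansion of 4-alkenyl-, 4-aryl- and 4-heteroaryl-cyclobutenones to phenols (squarate-based benzannulation), with the C5=C6 bond of the γ-pyranone as the alkene partner. Ring A is therefore closed in a 6π electrocyclic mode, and no stereocenter survives: the racemic C4 of 14 becomes the sp2 carbon C8, and the transient C4a center of 16 is erased on tautomerization. The step needs regiocontrol and the correct vinylketene geometry; regiocontrol is built in, because pyranone C6 has only one olefinic neighbour (C5, the other neighbour being the ring oxygen) and the two methoxy groups sit on the former cyclobutene carbons, so OH, OMe, OMe and H can only appear at C5, C6, C7 and C8. The geometry should correct itself, since ring opening is reversible and only the isomer with the pyranonyl group cis to the ketene is removed by the irreversible closure. High dilution and dry, degassed solvent are meant to keep the ketene from dimerizing or being trapped by water.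

**Step 11**
Reactants: 17 2-[2-(benzyloxy)-4,5,6-trimethoxyphenyl]-5-hydroxy-6,7-dimethoxy-4H-chromen-4-one
Product: 18 5,6'-dihydroxy-6,7,2',3',4'-pentamethoxyflavone
Conditions: H2 (1 atm), 10% Pd/C, EtOAc–MeOH, rt
Reagents that add atoms: none
Why: Catalytic hydrogenolysis of the aryl benzyl ether; the chromone C2=C3 bond, the methyl ethers and the chelated 5-OH should be inert at 1 atm and room temperature.

**Compound list**

1 | 3,4,5-trimethoxyphenol | COc1cc(O)cc(OC)c1OC | starting material
2 | 1-(2-hydroxy-4,5,6-trimethoxyphenyl)ethan-1-one | CC(=O)c1c(O)cc(OC)c(OC)c1OC | intermediate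
3 | benzyl bromide | BrCc1ccccc1 | starting material
4 | 1-[2-(benzyloxy)-4,5,6-trimethoxyphenyl]ethan-1-one | CC(=O)c1c(OCc2ccccc2)cc(OC)c(OC)c1OC | intermediate
5 | (E)-3-ethoxyacryloyl chloride | CCO/C=C/C(Cl)=O | starting material
6 | (E)-1-[2-(benzyloxy)-4,5,6-trimethoxyphenyl]-5-ethoxypent-4-ene-1,3-dione (drawn as the diketone, present largely as its enol) | CCO/C=C/C(=O)CC(=O)c1c(OCc2ccccc2)cc(OC)c(OC)c1OC | intermediate
7 | 2-[2-(benzyloxy)-4,5,6-trimethoxyphenyl]-4H-pyran-4-one | COc1cc(OCc2ccccc2)c(-c2cc(=O)cco2)c(OC)c1OC | intermediate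
8 | {6-[2-(benzyloxy)-4,5,6-trimethoxyphenyl]-4-oxo-4H-pyran-2-yl}zinc chloride (as its LiCl complex, not isolated) | COc1cc(OCc2ccccc2)c(-c2cc(=O)cc([Zn]Cl)o2)c(OC)c1OC | intermediate
9 | 2-[2-(benzyloxy)-4,5,6-trimethoxyphenyl]-6-iodo-4H-pyran-4-one | COc1cc(OCc2ccccc2)c(-c2cc(=O)cc(I)o2)c(OC)c1OC | intermediate
10 | 2-[2-(benzyloxy)-4,5,6-trimethoxyphenyl]-6-(tributylstannyl)-4H-pyran-4-one | CCCC[Sn](CCCC)(CCCC)c1cc(=O)cc(-c2c(OCc3ccccc3)cc(OC)c(OC)c2OC)o1 | intermediate
11 | dimethyl squarate (3,4-dimethoxycyclobut-3-ene-1,2-dione) | COC1=C(OC)C(=O)C1=O | starting material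
12 | 4-hydroxy-2,3-dimethoxycyclobut-2-en-1-one (racemic) | COC1=C(OC)C(=O)C1O | intermediate
13 | 4-chloro-2,3-dimethoxycyclobut-2-en-1-one (racemic) | COC1=C(OC)C(=O)C1Cl | intermediate
14 | 2-[2-(benzyloxy)-4,5,6-trimethoxyphenyl]-6-(2,3-dimethoxy-4-oxocyclobut-2-en-1-yl)-4H-pyran-4-one (racemic) | COC1=C(OC)C(=O)C1c1cc(=O)cc(-c2c(OCc3ccccc3)cc(OC)c(OC)c2OC)o1 | intermediate
15 | 4-{6-[2-(benzyloxy)-4,5,6-trimethoxyphenyl]-4-oxo-4H-pyran-2-yl}-2,3-dimethoxybuta-1,3-dien-1-one, the vinylketene with the pyranonyl group cis to the ketene carbon (not isolated) | COC(=C=O)/C(OC)=C\c1cc(=O)cc(-c2c(OCc3ccccc3)cc(OC)c(OC)c2OC)o1 | intermediate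
16 | 2-[2-(benzyloxy)-4,5,6-trimethoxyphenyl]-6,7-dimethoxy-4aH-chromene-4,5-dione (racemic, not isolated) | COC1=C(OC)C(=O)C2C(=O)C=C(-c3c(OCc4ccccc4)cc(OC)c(OC)c3OC)OC2=C1 | intermediate
17 | 2-[2-(benzyloxy)-4,5,6-trimethoxyphenyl]-5-hydroxy-6,7-dimethoxy-4H-chromen-4-one (6'-O-benzyl ether of the target) | COc1cc(OCc2ccccc2)c(-c2cc(=O)c3c(O)c(OC)c(OC)cc3o2)c(OC)c1OC | intermediate
18 | 5,6'-dihydroxy-6,7,2',3',4'-pentamethoxyflavone | COc1cc(O)c(-c2cc(=O)c3c(O)c(OC)c(OC)cc3o2)c(OC)c1OC | target

**Step count**

Total: 11 steps. Longest linear sequence: 9 steps (steps 1–6, 9, 10 and 11, from compound 1). The squarate branch (steps 7 and 8) joins at step 9.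

**Steps most likely to fail, with fallbacks**

Step 9. The electron-poor pyranonyl group may move from tin to palladium too slowly, so that the oxocyclobutenyl–palladium intermediate decomposes, or the new bond may form at the methoxy-bearing allyl terminus. The fallback sets out from pyranone 7 and leaves out iodide 9 and stannane 10. Compound 7 is zincated as in step 5 to the organozinc 8, and this solution is coupled directly with chloride 13 in a Negishi-type reaction (Pd(PPh3)4, THF, room temperature), transmetalation from zinc being much faster than from tin. The detour comes back to the route at compound 14 and makes no compound outside the list, entry F0.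

Step 10. The vinylketene may be lost to dimerization or to addition of trace nucleophiles faster than it closes, because the isomer that can cyclize (pyranonyl group turned inward) is the sterically disfavoured one. The precursor may also isomerize through its acidic ring hydrogen before it opens. The fallback builds the flavone by the chalcone route and sets out from compounds 1, 2 and 3. Phenol 1 is benzylated with 3 (K2CO3, DMF) to 5-(benzyloxy)-1,2,3-trimethoxybenzene F1. Vilsmeier–Haack formylation (POCl3, DMF) at one of its two equivalent free positions gives 2-(benzyloxy)-4,5,6-trimethoxybenzaldehyde F2. Claisen–Schmidt condensation of F2 with ketone 2 (KOH, EtOH) gives (E)-3-[2-(benzyloxy)-4,5,6-trimethoxyphenyl]-1-(2-hydroxy-4,5,6-trimethoxyphenyl)prop-2-en-1-one F3. Oxidative cyclization (catalytic I2, DMSO, 120 °C) gives 2-[2-(benzyloxy)-4,5,6-trimethoxyphenyl]-5,6,7-trimethoxy-4H-chromen-4-one F4. BCl3 in CH2Cl2 (−78 → 0 °C) should then cleave both the benzyl ether and the 5-methoxy group, the one chelated to the C4 carbonyl, and the detour comes back to the route at the target 18.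

Step 8. The activated alcohol may ionize toward the methoxy-stabilized cation and lose methanol to give the methoxycyclobutenedione, or the chloride may hydrolyse during isolation. The fallback sets out from alcohol 12 and avoids the chloride. Acetylation (Ac2O, pyridine, catalytic 4-dimethylaminopyridine, 0 °C) gives 2,3-dimethoxy-4-oxocyclobut-2-en-1-yl acetate F5, a more robust allylic electrophile. F5 is coupled with stannane 10 in a Stille coupling of an allylic acetate (Pd2(dba)3, LiCl, DMF, 40 °C), which passes through the same η3-oxocyclobutenyl palladium intermediate. The detour comes back to the route at compound 14.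

**Further compounds**

F0 | step 9 | none | none
F1 | step 10 | 5-(benzyloxy)-1,2,3-trimethoxybenzene | COc1cc(OCc2ccccc2)cc(OC)c1OC
F2 | step 10 | 2-(benzyloxy)-4,5,6-trimethoxybenzaldehyde | COc1cc(OCc2ccccc2)c(C=O)c(OC)c1OC
F3 | step 10 | (E)-3-[2-(benzyloxy)-4,5,6-trimethoxyphenyl]-1-(2-hydroxy-4,5,6-trimethoxyphenyl)prop-2-en-1-one | COc1cc(O)c(C(=O)/C=C/c2c(OCc3ccccc3)cc(OC)c(OC)c2OC)c(OC)c1OC
F4 | step 10 | 2-[2-(benzyloxy)-4,5,6-trimethoxyphenyl]-5,6,7-trimethoxy-4H-chromen-4-one | COc1cc(OCc2ccccc2)c(-c2cc(=O)c3c(OC)c(OC)c(OC)cc3o2)c(OC)c1OC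
F5 | step 8 | 2,3-dimethoxy-4-oxocyclobut-2-en-1-yl acetate (racemic) | CC(=O)OC1C(OC)=C(OC)C1=O
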